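**Retrosynthetic overview** (locants are those of the cyclopenta[c]pyridine core)
- C3–C1′ bond: Suzuki–Miyaura coupling of a 3-chloro bicyclic core with a (1E,3E,5S)-dienyl pinacol boronate, the latter from (S)-2-methylbutan-1-ol by Wittig and boron-Wittig olefinations.
- C7–C7a bond (closure of the five-membered ring): rhodium-catalysed ring expansion of a β-lactone standing on C4 of a 3-borylpyridine, i.e. transfer of the lactone acyl carbon from the C5 oxygen to the pyridine carbon.
- C5–C6 bond, both quaternary stereocentres and the acetate: alkaloid-catalysed ketene–ketoester [2+2] of acetoxy(methyl)ketene with a pyridin-4-yl glyoxylate made from 5-bromo-2-chloropyridine and dimethyl oxalate.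
- Enabling feature: the C5 hydroxyl oxygen, C5, C6 and the C7 carbonyl carbon form a β-hydroxy ketone unit, so C7 can be stored as the acyl carbon of a four-membered lactone ring (O–C7–C6–C5) whose C5 already carries the pyridine ring; the pyridine carbon C7a, ortho to C4a, then takes C7 over from oxygen.
- Ring order: pyridine ring purchased; temporary four-membered lactone ring in step 2; cyclopentanone ring in step 4 by expansion of the lactone ring.

Key step: step 4

The pseudoenantiomer of the alkaloid catalyst in step 2 is chosen to deliver the (2R,3S) lactone.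

**Step 1**
Reactants: 1 5-bromo-2-chloropyridine; 2 dimethyl oxalate
Product: 4 methyl 2-(5-bromo-2-chloropyridin-4-yl)-2-oxoacetate, via 5-bromo-2-chloro-4-lithiopyridine 3 (not isolated)
Conditions: LiN(i-Pr)2 (1.05 equiv), THF, −78 °C, 30 min; inverse addition to 2 (3 equiv), THF, −78 °C; AcOH quench
Reagents that add atoms: none
Why: Directed ortho-lithiation removes the most acidic proton (C4–H, ortho to bromine and γ to nitrogen), and at −78 °C aryllithium 3 should be acylated by excess oxalate before a halogen dance sets in, the tetrahedral adduct preventing double addition.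

**Step 2**
Reactants: 4 methyl 2-(5-bromo-2-chloropyridin-4-yl)-2-oxoacetate; 5 (S)-2-acetoxypropanoyl chloride
Product: 7 methyl (2R,3S)-3-acetoxy-2-(5-bromo-2-chloropyridin-4-yl)-3-methyl-4-oxooxetane-2-carboxylate, via acetoxy(methyl)ketene 6 (not isolated)
Conditions: 5 (2 equiv, slow addition), i-Pr2NEt (2.5 equiv), O-trimethylsilylquinidine or O-trimethylsilylquinine (15 mol %, the one that leads to the 2R,3S series), LiClO4 (50 mol %), CH2Cl2/Et2O, −78 → −40 °C
Reagents that add atoms: none
Why: Cinchona-alkaloid-catalysed formal ketene–ketone [2+2] cycloaddition (aldol-lactonisation), in which the stereocentre of 5 is erased on forming 6; the alkaloid-bound enolate should react on its open face (setting C3 as S), and a lithium-bridged closed transition state with the aryl group anti to the acylammonium carbon and the ketone oxygen gauche to the chelating acetoxy group should place aryl cis to acetoxy (setting C2 as R).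

**Step 3**
Reactants: 7 methyl (2R,3S)-3-acetoxy-2-(5-bromo-2-chloropyridin-4-yl)-3-methyl-4-oxooxetane-2-carboxylate
Product: 8 methyl (2R,3S)-3-acetoxy-2-[2-chloro-5-(4,4,5,5-tetramethyl-1,3,2-dioxaborolan-2-yl)pyridin-4-yl]-3-methyl-4-oxooxetane-2-carboxylate
Conditions: B2pin2 (1.3 equiv), Pd(dppf)Cl2 (5 mol %), KOAc (3 equiv), 1,4-dioxane, 80 °C
Reagents that add atoms: bis(pinacolato)diboron, CC1(C)OB(OC1(C)C)B1OC(C)(C)C(C)(C)O1
Why: Miyaura borylation, in which zerovalent palladium should insert into C–Br in preference to C–Cl, weakly basic KOAc should leave lactone, acetate and ester untouched, and aryl bromides with an ortho tertiary-alkyl group are known substrates.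

**Step 4**
Reactants: 8 methyl (2R,3S)-3-acetoxy-2-[2-chloro-5-(4,4,5,5-tetramethyl-1,3,2-dioxaborolan-2-yl)pyridin-4-yl]-3-methyl-4-oxooxetane-2-carboxylate
Product: 11 methyl (5R,6S)-6-acetoxy-3-chloro-5-hydroxy-6-methyl-7-oxo-6,7-dihydro-5H-cyclopenta[c]pyridine-5-carboxylate, via arylrhodium complex 9 (not isolated), via bridged rhodium alkoxide 10 (not isolated)
Conditions: [Rh(OH)(cod)]2 (3 mol %), 1,4-dioxane/H2O (10:1), 60 °C
Reagents that add atoms: none
Why: Proposed new method: transmetalation of the boronate to the hydroxorhodium catalyst gives arylrhodium 9, whose Rh–C bond adds across the strained lactone carbonyl from the lactone face carrying the pyridine ring to give bridged hemiketal alkoxide 10; 10 collapses by β-oxygen elimination of the endocyclic acyl C–O bond, releasing the strain of both small rings, and water protonates the resulting rhodium tertiary alkoxide to 11 and regenerates Rh–OH. The closest known reaction type is the rhodium-catalysed addition/ring-opening of 3-(2-borylaryl)cyclobutanones to 1-indanones, which passes through the all-carbon analogue of 10, together with organorhodium additions to ester carbonyls that end in β-alkoxide elimination. The five-membered ring C4a–C5–C6–C7–C7a is closed by 5-exo-trig attack of the metalated carbon C7a on acyl carbon C7, overall a 1,4-O-to-C acyl transfer that expands the four-membered lactone into the cyclopentanone. No stereocentre is created: C5 and C6 keep their configuration because no bond to either is broken (the C5–O bond persists as the C5–OH), and the bridgehead of 10 is fixed by the bridge and vanishes on collapse. The step needs chemoselectivity for the lactone carbonyl over the acetate and methyl ester carbonyls, for C–O over C–C cleavage in 10 and for cyclisation over protodeboronation: the β-lactone is the only strain-activated acyl group and arylrhodium species do not add to unactivated esters, alkoxide is a far better leaving group than a C6 carbanion, the reaction is intramolecular, and the neutral aqueous medium should protonate the rhodium alkoxide before retro-aldol cleavage, while acetyl migration is disfavoured by the trans arrangement of the two oxygens on the five-membered ring.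

**Step 5**
Reactants: 12 (S)-2-methylbutan-1-ol; 13 ethyl 2-(triphenylphosphoranylidene)propanoate
Product: 15 ethyl (S,E)-2,4-dimethylhex-2-enoate, via (S)-2-methylbutanal 14 (not isolated)
Conditions: PhI(OAc)2 (1.1 equiv), TEMPO (10 mol %), CH2Cl2, 0 °C → rt; then 13 (1.5 equiv), rt
Reagents that add atoms: none
Why: One-pot TEMPO oxidation and Wittig olefination, in which the configurationally labile aldehyde 14 is trapped as it forms and the stabilised ylide should give the E-trisubstituted enoate; the stereocentre comes from the chiral pool.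

**Step 6**
Reactants: 15 ethyl (S,E)-2,4-dimethylhex-2-enoate
Product: 16 (S,E)-2,4-dimethylhex-2-en-1-ol
Conditions: i-Bu2AlH (2.5 equiv), CH2Cl2, −78 → 0 °C; aqueous potassium sodium tartrate work-up
Reagents that add atoms: none
Why: 1,2-Hydride reduction of the conjugated ester to the allylic alcohol, which should leave alkene geometry and the allylic stereocentre untouched.

**Step 7**
Reactants: 16 (S,E)-2,4-dimethylhex-2-en-1-ol
Product: 17 (S,E)-2,4-dimethylhex-2-enal
Conditions: PhI(OAc)2 (1.1 equiv), TEMPO (10 mol %), CH2Cl2, rt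
Reagents that add atoms: none
Why: TEMPO-catalysed oxidation of the allylic alcohol should stop at the aldehyde under nearly neutral conditions, without E/Z isomerisation or loss of the γ-stereocentre.

**Step 8**
Reactants: 17 (S,E)-2,4-dimethylhex-2-enal; 18 bis(4,4,5,5-tetramethyl-1,3,2-dioxaborolan-2-yl)methane
Product: 20 2-[(1E,3E,5S)-3,5-dimethylhepta-1,3-dien-1-yl]-4,4,5,5-tetramethyl-1,3,2-dioxaborolane, via lithiated bis(boryl)methane 19 (not isolated)
Conditions: 18 (1.2 equiv), lithium 2,2,6,6-tetramethylpiperidide (1.2 equiv, from the amine and n-BuLi), THF, 0 °C; then 17, −78 °C → rt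
Reagents that add atoms: none
Why: Boron-Wittig olefination, in which the preformed α-boryl carbanion 19 adds 1,2 to the enal and syn elimination of the O–B pair should give the trans-alkenyl boronate, with no free amide base left to deprotonate the enal.

**Step 9**
Reactants: 11 methyl (5R,6S)-6-acetoxy-3-chloro-5-hydroxy-6-methyl-7-oxo-6,7-dihydro-5H-cyclopenta[c]pyridine-5-carboxylate; 20 2-[(1E,3E,5S)-3,5-dimethylhepta-1,3-dien-1-yl]-4,4,5,5-tetramethyl-1,3,2-dioxaborolane
Product: 21 methyl (5R,6S)-6-acetoxy-3-[(1E,3E,5S)-3,5-dimethylhepta-1,3-dien-1-yl]-5-hydroxy-6-methyl-7-oxo-6,7-dihydro-5H-cyclopenta[c]pyridine-5-carboxylate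
Conditions: 20 (1.3 equiv), Pd(dppf)Cl2 (5 mol %), CsF (3 equiv), degassed 1,4-dioxane, 60 °C
Reagents that add atoms: none
Why: Suzuki–Miyaura coupling, in which the C3–Cl bond is activated for oxidative addition by the ring nitrogen and the para keto group, fluoride activates the boronate without a strong Brønsted base, and both alkene geometries should be retained.

**Compound list**
1 | 5-bromo-2-chloropyridine | Clc1ccc(Br)cn1 | starting material
2 | dimethyl oxalate | COC(=O)C(=O)OC | starting material
3 | 5-bromo-2-chloro-4-lithiopyridine | [Li]c1cc(Cl)ncc1Br | intermediate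
4 | methyl 2-(5-bromo-2-chloropyridin-4-yl)-2-oxoacetate | COC(=O)C(=O)c1cc(Cl)ncc1Br | intermediate
5 | (S)-2-acetoxypropanoyl chloride | C[C@H](OC(C)=O)C(Cl)=O | starting material
6 | acetoxy(methyl)ketene (1-oxoprop-1-en-2-yl acetate) | CC(OC(C)=O)=C=O | intermediate
7 | methyl (2R,3S)-3-acetoxy-2-(5-bromo-2-chloropyridin-4-yl)-3-methyl-4-oxooxetane-2-carboxylate | O=C1O[C@@](c2cc(Cl)ncc2Br)(C(=O)OC)[C@]1(C)OC(C)=O | intermediate
8 | methyl (2R,3S)-3-acetoxy-2-[2-chloro-5-(4,4,5,5-tetramethyl-1,3,2-dioxaborolan-2-yl)pyridin-4-yl]-3-methyl-4-oxooxetane-2-carboxylate | O=C1O[C@@](c2cc(Cl)ncc2B3OC(C)(C)C(C)(C)O3)(C(=O)OC)[C@]1(C)OC(C)=O | intermediate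
9 | (cycloocta-1,5-diene){4-[(2R,3S)-3-acetoxy-2-(methoxycarbonyl)-3-methyl-4-oxooxetan-2-yl]-6-chloropyridin-3-yl}rhodium | O=C1O[C@@](c2cc(Cl)ncc2[Rh])(C(=O)OC)[C@]1(C)OC(C)=O.C1=CCCC=CCC1 | intermediate
10 | (cycloocta-1,5-diene)rhodium alkoxide of methyl (5R,6S,7R)-6-acetoxy-3-chloro-7-hydroxy-6-methyl-5,7-epoxy-6,7-dihydro-5H-cyclopenta[c]pyridine-5-carboxylate (Rh on the C7 oxygen) | [Rh]O[C@]12O[C@](C(=O)OC)(c3cc(Cl)ncc31)[C@]2(C)OC(C)=O.C1=CCCC=CCC1 | intermediate
11 | methyl (5R,6S)-6-acetoxy-3-chloro-5-hydroxy-6-methyl-7-oxo-6,7-dihydro-5H-cyclopenta[c]pyridine-5-carboxylate | Clc1cc2c(cn1)C(=O)[C@@](C)(OC(C)=O)[C@@]2(O)C(=O)OC | intermediate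
12 | (S)-2-methylbutan-1-ol | CC[C@H](C)CO | starting material
13 | ethyl 2-(triphenylphosphoranylidene)propanoate | CCOC(=O)C(C)=P(c1ccccc1)(c1ccccc1)c1ccccc1 | starting material
14 | (S)-2-methylbutanal | CC[C@H](C)C=O | intermediate
15 | ethyl (S,E)-2,4-dimethylhex-2-enoate | CC[C@H](C)/C=C(C)/C(=O)OCC | intermediate
16 | (S,E)-2,4-dimethylhex-2-en-1-ol | CC[C@H](C)/C=C(C)/CO | intermediate
17 | (S,E)-2,4-dimethylhex-2-enal | CC[C@H](C)/C=C(C)/C=O | intermediate
18 | bis(4,4,5,5-tetramethyl-1,3,2-dioxaborolan-2-yl)methane | CC1(C)OB(CB2OC(C)(C)C(C)(C)O2)OC1(C)C | starting material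
19 | lithio-bis(4,4,5,5-tetramethyl-1,3,2-dioxaborolan-2-yl)methane | [Li]C(B1OC(C)(C)C(C)(C)O1)B1OC(C)(C)C(C)(C)O1 | intermediate
20 | 2-[(1E,3E,5S)-3,5-dimethylhepta-1,3-dien-1-yl]-4,4,5,5-tetramethyl-1,3,2-dioxaborolane | CC[C@H](C)/C=C(C)/C=C/B1OC(C)(C)C(C)(C)O1 | intermediate
21 | methyl (5R,6S)-6-acetoxy-3-[(1E,3E,5S)-3,5-dimethylhepta-1,3-dien-1-yl]-5-hydroxy-6-methyl-7-oxo-6,7-dihydro-5H-cyclopenta[c]pyridine-5-carboxylate | CC[C@H](C)/C=C(C)/C=C/c1cc2c(cn1)C(=O)[C@@](C)(OC(C)=O)[C@@]2(O)C(=O)OC | target

**Totals**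
Total step count: 9. Longest linear sequence: 5 steps (1 → 2 → 3 → 4 → 9, or 5 → 6 → 7 → 8 → 9).

**Steps most likely to fail**

1. Step 4. Protodeboronation of the arylrhodium species may outrun carbonyl insertion through the strained bridged transition state, or the aryl–metal carbon may attack the cis acetate carbonyl (six-membered transition state) and transfer the acetyl group to carbon. The fallback sets out from 7 and needs no boron. The lactone is opened at the acyl carbon with Me2AlN(OMe)Me (from AlMe3 and N,O-dimethylhydroxylamine hydrochloride, CH2Cl2, 0 °C) to give methyl (2R,3S)-3-acetoxy-2-(5-bromo-2-chloropyridin-4-yl)-2-hydroxy-4-[methoxy(methyl)amino]-3-methyl-4-oxobutanoate F1. The tertiary hydroxyl is silylated (Me3SiOTf, 2,6-lutidine, CH2Cl2) to give methyl (2R,3S)-3-acetoxy-2-(5-bromo-2-chloropyridin-4-yl)-4-[methoxy(methyl)amino]-3-methyl-4-oxo-2-[(trimethylsilyl)oxy]butanoate F2, which blocks acetyl migration in the open chain. Bromine–magnesium exchange with i-PrMgCl·LiCl (THF, −20 °C) and Parham-type cyclisation of the pyridylmagnesium onto the N-methoxy-N-methylamide then give methyl (5R,6S)-6-acetoxy-3-chloro-6-methyl-7-oxo-5-[(trimethylsilyl)oxy]-6,7-dihydro-5H-cyclopenta[c]pyridine-5-carboxylate F3. HF·pyridine removes the silyl group and the route is rejoined at 11.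

2. Step 2. Facial selectivity at the keto group may be poor (aryl ending cis to methyl), or enantioselectivity may be low with an acyloxy(alkyl)ketene, and ketene formation from the α-branched acid chloride may be sluggish. The fallback sets out from 4 and uses substrate control. (R)-Lactic acid and pivalaldehyde (acid catalysis, azeotropic water removal) give (2R,5R)-2-tert-butyl-5-methyl-1,3-dioxolan-4-one F4. Its lithium enolate (LiN(i-Pr)2, THF, −78 °C) adds to the keto group of 4 anti to the tert-butyl group to give methyl (2R)-2-(5-bromo-2-chloropyridin-4-yl)-2-[(2R,4S)-2-tert-butyl-4-methyl-5-oxo-1,3-dioxolan-4-yl]-2-hydroxyacetate F5, the carbinol epimer being removed by chromatography. Aqueous trifluoroacetic acid cleaves the acylal to (2S,3R)-3-(5-bromo-2-chloropyridin-4-yl)-2,3-dihydroxy-4-methoxy-2-methyl-4-oxobutanoic acid F6. Carboxyl activation with PhSO2Cl in pyridine closes the only possible lactone, methyl (2R,3S)-2-(5-bromo-2-chloropyridin-4-yl)-3-hydroxy-3-methyl-4-oxooxetane-2-carboxylate F7, with retention at the carbinol carbon. Acetylation of the one remaining hydroxyl (Ac2O, Et3N, DMAP, CH2Cl2) rejoins the route at 7.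

3. Step 9. Fluoride-promoted retro-aldol opening and re-closure of the β-hydroxy ketone may erode configurational purity at C5 and C6, or transmetalation of the pinacol boronate may be slow. The fallback sets out from 17 and avoids base. CrCl2-mediated Takai-type olefination with Bu3SnCHBr2 (LiI, THF/DMF) gives tributyl[(1E,3E,5S)-3,5-dimethylhepta-1,3-dien-1-yl]stannane F8. A neutral Stille coupling of F8 with 11 (Pd(PPh3)4, CuI, DMF, 50 °C) gives 21 directly.

**Further compounds**
F1 | step 4 | methyl (2R,3S)-3-acetoxy-2-(5-bromo-2-chloropyridin-4-yl)-2-hydroxy-4-[methoxy(methyl)amino]-3-methyl-4-oxobutanoate | CON(C)C(=O)[C@@](C)(OC(C)=O)[C@@](O)(C(=O)OC)c1cc(Cl)ncc1Br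
F2 | step 4 | methyl (2R,3S)-3-acetoxy-2-(5-bromo-2-chloropyridin-4-yl)-4-[methoxy(methyl)amino]-3-methyl-4-oxo-2-[(trimethylsilyl)oxy]butanoate | CON(C)C(=O)[C@@](C)(OC(C)=O)[C@@](O[Si](C)(C)C)(C(=O)OC)c1cc(Cl)ncc1Br
F3 | step 4 | methyl (5R,6S)-6-acetoxy-3-chloro-6-methyl-7-oxo-5-[(trimethylsilyl)oxy]-6,7-dihydro-5H-cyclopenta[c]pyridine-5-carboxylate | Clc1cc2c(cn1)C(=O)[C@@](C)(OC(C)=O)[C@@]2(O[Si](C)(C)C)C(=O)OC
F4 | step 2 | (2R,5R)-2-tert-butyl-5-methyl-1,3-dioxolan-4-one | C[C@H]1O[C@@H](C(C)(C)C)OC1=O
F5 | step 2 | methyl (2R)-2-(5-bromo-2-chloropyridin-4-yl)-2-[(2R,4S)-2-tert-butyl-4-methyl-5-oxo-1,3-dioxolan-4-yl]-2-hydroxyacetate | COC(=O)[C@@](O)(c1cc(Cl)ncc1Br)[C@]2(C)O[C@@H](C(C)(C)C)OC2=O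
F6 | step 2 | (2S,3R)-3-(5-bromo-2-chloropyridin-4-yl)-2,3-dihydroxy-4-methoxy-2-methyl-4-oxobutanoic acid | COC(=O)[C@@](O)(c1cc(Cl)ncc1Br)[C@](C)(O)C(=O)O
F7 | step 2 | methyl (2R,3S)-2-(5-bromo-2-chloropyridin-4-yl)-3-hydroxy-3-methyl-4-oxooxetane-2-carboxylate | O=C1O[C@@](c2cc(Cl)ncc2Br)(C(=O)OC)[C@]1(C)O
F8 | step 9 | tributyl[(1E,3E,5S)-3,5-dimethylhepta-1,3-dien-1-yl]stannane | CC[C@H](C)/C=C(C)/C=C/[Sn](CCCC)(CCCC)CCCC
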